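**Retrosynthetic overview**
1. Ring A (C4a, C5, C6, C7, C8, C8a) is built last and de novo. C6 lies between C5–OH and C7–OH just as the α-carbon of a β-keto ester lies between its two carbonyl carbons. The hydrated geranyl chain is therefore put on tert-butyl acetoacetate (future C5–C8) by plain alkylation, and no C6/C8 choice on a phloroglucinol ever arises.
2. Key disconnection C4a–C5: keto ester 17 loses tBuOH to give an acylketene, which closes by a 6π process onto the C4a=C8a enol ether of ring C and aromatises to the 5,7-dihydroxy-6-alkyl ring A. The medium is neutral, so the base-labile C2 is spared.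
3. C8–C8a: vinylogous Mukaiyama–Michael addition of bis(silyloxy)diene 13 to dihydropyranone 5, then Saegusa–Ito re-oxidation.
4. Ring C and C2 (S): catalytic asymmetric hetero-Diels–Alder reaction of aldehyde 2 (ring B) with a 1-methoxy-3-silyloxydiene, forming C2–C3 and O1–C8a.
5. Ring order: B (bought), then C (step 2), then A (step 10). The tertiary alcohol comes from distal-selective hydration of geraniol.

Key step: step 10

Remarks and assumptions
- Flavanone numbering (O1, C2, C3, C4, C4a, C5–C8, C8a) is used for the corresponding atoms of all intermediates.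
- Abbreviations: TBS = tert-butyldimethylsilyl; TMS = trimethylsilyl; Ar = 3,4-bis(TBSO)phenyl; R = (E)-3,7-dimethyl-7-(TMSO)oct-2-enyl.
- Assumption: (S)-BINOL/Ti(IV) is taken to direct the diene to the Si face of the aldehyde, by analogy with additions to aromatic aldehydes under the same catalyst. If the sense proves opposite, (R)-BINOL is used.
- Centres that are formed as mixtures and erased later (C6, C8a, C4a, S, Se) are left undefined in the SMILES.

**Route**

Step 1
Reactants: 1 3,4-dihydroxybenzaldehyde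
Product: 2 3,4-bis(tert-butyldimethylsilyloxy)benzaldehyde
Conditions: TBSCl (2.4 equiv), imidazole, DMF, rt
Reagents that add atoms: TBSCl, CC(C)(C)[Si](C)(C)Cl
Why: Imidazole-promoted silyl ether formation caps both phenols, leaves the aldehyde untouched and allows a single fluoride unmasking at the end.

Step 2
Reactants: 2 3,4-bis(TBSO)benzaldehyde; 3 (E)-1-methoxy-3-(trimethylsilyloxy)buta-1,3-diene
Product: 5 (2S)-2-Ar-2,3-dihydro-4H-pyran-4-one, via silylated aldol adduct 4 (not isolated)
Conditions: (S)-BINOL (20 mol %), Ti(OiPr)4 (10 mol %), 4 Å MS, Et2O, −20 °C; then TFA, CH2Cl2, 0 °C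
Reagents that add atoms: none
Why: Catalytic asymmetric hetero-Diels–Alder reaction in its Mukaiyama-aldol/cyclisation mode, in which the chiral Ti(IV) Lewis acid exposes the Si face of the aldehyde to the diene terminus and so sets C2 as S, after which acid closes O1–C8a with loss of methanol.

Step 3
Reactants: 6 geraniol
Product: 8 (E)-3,7-dimethyloct-2-ene-1,7-diol, via acetoxymercurial 7 (not isolated)
Conditions: Hg(OAc)2 (1.0 equiv), THF/H2O 1:1, 0 °C; then 3 M NaOH, NaBH4, 0 °C
Reagents that add atoms: water, O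
Why: Oxymercuration–demercuration (Markovnikov hydration) should take the distal trisubstituted alkene first because the proximal one is deactivated by the allylic oxygen, and water ends up on the tertiary carbon.

Step 4
Reactants: 8 (E)-3,7-dimethyloct-2-ene-1,7-diol
Product: 9 (E)-8-bromo-2,6-dimethyloct-6-en-2-ol
Conditions: CBr4, PPh3, CH2Cl2, 0 °C
Reagents that add atoms: carbon tetrabromide, BrC(Br)(Br)Br
Why: In the Appel reaction only the unhindered primary allylic alcohol forms the oxyphosphonium salt, which bromide displaces by SN2 without allylic shift or loss of the E geometry.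

Step 5
Reactants: 9 (E)-8-bromo-2,6-dimethyloct-6-en-2-ol; 10 tert-butyl acetoacetate
Product: 11 tert-butyl (E)-2-acetyl-9-hydroxy-5,9-dimethyldec-4-enoate
Conditions: 10 (1.5 equiv), NaH (1.4 equiv), THF, 0 °C; then 9, 0 °C to rt
Reagents that add atoms: none
Why: Acetoacetic ester alkylation (SN2 of the stabilised sodium enolate on the primary allylic bromide) places the side chain on the carbon that becomes C6, the enolate being too weak a base to disturb the tertiary alcohol and the excess of 10 limiting dialkylation.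

Step 6
Reactants: 11 tert-butyl (E)-2-acetyl-9-hydroxy-5,9-dimethyldec-4-enoate
Product: 12 tert-butyl 2-R-3-(trimethylsilyloxy)but-2-enoate
Conditions: TMSCl (3 equiv), Et3N (3.5 equiv), DMAP (cat), toluene, rt
Reagents that add atoms: TMSCl, C[Si](C)(C)Cl
Why: O-silylation of the β-keto ester enol, the first stage of the standard two-stage synthesis of 1,3-bis(silyloxy)dienes, caps the tertiary alcohol in the same operation.

Step 7
Reactants: 12 tert-butyl 2-R-3-(trimethylsilyloxy)but-2-enoate
Product: 13 1-tert-butoxy-2-R-1,3-bis(trimethylsilyloxy)buta-1,3-diene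
Conditions: LDA (1.2 equiv), THF, −78 °C; TMSCl, −78 °C to rt; non-aqueous work-up
Reagents that add atoms: TMSCl, C[Si](C)(C)Cl
Why: Kinetic γ-deprotonation of the β-silyloxy enoate and O-silylation of the extended ester enolate give the masked β-keto ester dianion, a preparation that is established for 2-alkyl acetoacetates.

Step 8
Reactants: 5 (2S)-2-Ar-2,3-dihydro-4H-pyran-4-one; 13 1-tert-butoxy-2-R-1,3-bis(trimethylsilyloxy)buta-1,3-diene
Product: 16 tert-butyl 4-[(6S)-6-Ar-4-(TBSO)-5,6-dihydro-2H-pyran-2-yl]-2-R-3-oxobutanoate, via silyloxy oxocarbenium triflate 14 (not isolated), via TMS enol ether adduct 15 (not isolated)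
Conditions: 5, TBSOTf (1.1 equiv), 2,6-di-tert-butylpyridine (0.2 equiv), CH2Cl2, −78 °C; then 13 (1.3 equiv), −78 °C; Et3N, aq NaHCO3
Reagents that add atoms: TBSOTf, CC(C)(C)[Si](C)(C)OS(=O)(=O)C(F)(F)F
Why: In this vinylogous Mukaiyama–Michael addition the silyl triflate turns the vinylogous ester into cation 14, which the terminal CH2 (C8) of 13 attacks at C8a as known for this diene class with chromones and for silyl enol ethers with dihydropyranones, and the new centres C8a and C6 form as mixtures that steps 9 and 10 erase.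

Step 9
Reactants: 16 tert-butyl 4-[(6S)-6-Ar-4-(TBSO)-5,6-dihydro-2H-pyran-2-yl]-2-R-3-oxobutanoate
Product: 17 tert-butyl 4-[(2S)-2-Ar-4-oxo-3,4-dihydro-2H-pyran-6-yl]-2-R-3-oxobutanoate
Conditions: Pd(OAc)2 (1.05 equiv), MeCN, rt
Reagents that add atoms: none
Why: In the Saegusa–Ito oxidation Pd(II) exchanges with the regiodefined C4=C4a silyl enol ether and β-hydride elimination can only take the C8a–H, so the enone returns at C4a=C8a and the C2–C3 side stays untouched.

Step 10
Reactants: 17 tert-butyl 4-[(2S)-2-Ar-4-oxo-3,4-dihydro-2H-pyran-6-yl]-2-R-3-oxobutanoate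
Product: 21 (2S)-2-Ar-5,7-dihydroxy-6-R-chroman-4-one, via acylketene 18 (not isolated), via hydroxydienylketene 19 (not isolated), via cyclohexadienone 20 (not isolated)
Conditions: xylenes (0.005 M), 140 °C, slow N2 sweep to remove tBuOH, silanised glassware
Reagents that add atoms: none
Why: Proposed new method: heating the enolisable tert-butyl β-keto ester should expel tert-butanol through a six-membered transition state to give acylketene 18; enolisation of C7=O towards the doubly activated C8 methylene then gives hydroxydienylketene 19, whose C5=C6–C7=C8–C8a=C4a array closes ring A by a 6π electrocyclisation (C5–C4a bond, six-membered carbocycle) to dienone 20, which tautomerises irreversibly to the phloroglucinol ring. The closest known reaction types are the thermolysis of tert-butyl β-keto esters to acylketenes, the terminal dienylketene electrocyclisation of the Danheiser and Moore benzannulations, the Conrad–Limpach type thermal cyclisation, and the biomimetic Claisen cyclisation of 3,5,7-triketo esters to acylphloroglucinols; the new element is the capture of such an acylketene by the α-carbon of a cyclic vinylogous ester. No stereocentre is created, since C6 and C4a end up sp2, and C2 is a spectator that should keep its configuration because the medium holds neither acid nor base to trigger retro-oxa-Michael opening of ring C. The regiochemistry (chain on C6, not C8) is fixed by constitution, because R sits on the carbon between C5 and C7. Chemoselectivity is secured by the substrate: O1 is tied up as the ring ether so no 2-pyranone can form by O-acylation, aldol attack of C6 on C4=O would give a quaternary carbon that cannot aromatise and therefore reverts, and high dilution with removal of tert-butanol suppresses ketene dimerisation and re-addition.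

Step 11
Reactants: 21 (2S)-2-Ar-5,7-dihydroxy-6-R-chroman-4-one
Product: 22 prokinawan
Conditions: Et3N·3HF, THF, 0 °C to rt; pH 7 buffer
Reagents that add atoms: none
Why: Fluoride-mediated desilylation in a weakly acidic buffered medium should remove all three silyl groups without endangering the base-labile C2 centre or the acid-labile tertiary alcohol and ortho-allyl phenol unit.

**Compound list**
1 | 3,4-dihydroxybenzaldehyde | O=Cc1ccc(O)c(O)c1 | starting material
2 | 3,4-bis(tert-butyldimethylsilyloxy)benzaldehyde | O=Cc1ccc(O[Si](C)(C)C(C)(C)C)c(O[Si](C)(C)C(C)(C)C)c1 | intermediate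
3 | (E)-1-methoxy-3-(trimethylsilyloxy)buta-1,3-diene | CO/C=C/C(=C)O[Si](C)(C)C | starting material
4 | (1E,5S)-5-Ar-1-methoxy-5-(trimethylsilyloxy)pent-1-en-3-one | CO/C=C/C(=O)C[C@@H](c1ccc(O[Si](C)(C)C(C)(C)C)c(O[Si](C)(C)C(C)(C)C)c1)O[Si](C)(C)C | intermediate
5 | (2S)-2-[3,4-bis(TBSO)phenyl]-2,3-dihydro-4H-pyran-4-one | O=C1C[C@@H](c2ccc(O[Si](C)(C)C(C)(C)C)c(O[Si](C)(C)C(C)(C)C)c2)OC=C1 | intermediate
6 | geraniol, (E)-3,7-dimethylocta-2,6-dien-1-ol | C/C(=C\CO)CCC=C(C)C | starting material
7 | (E)-6-(acetoxymercurio)-3,7-dimethyloct-2-ene-1,7-diol | C/C(=C\CO)CCC([Hg]OC(C)=O)C(C)(C)O | intermediate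
8 | (E)-3,7-dimethyloct-2-ene-1,7-diol | C/C(=C\CO)CCCC(C)(C)O | intermediate
9 | (E)-8-bromo-2,6-dimethyloct-6-en-2-ol | C/C(=C\CBr)CCCC(C)(C)O | intermediate
10 | tert-butyl acetoacetate | CC(=O)CC(=O)OC(C)(C)C | starting material
11 | tert-butyl (E)-2-acetyl-9-hydroxy-5,9-dimethyldec-4-enoate | C/C(=C\CC(C(C)=O)C(=O)OC(C)(C)C)CCCC(C)(C)O | intermediate
12 | tert-butyl (4E)-5,9-dimethyl-9-(trimethylsilyloxy)-2-[1-(trimethylsilyloxy)ethylidene]dec-4-enoate | C/C(=C\CC(C(=O)OC(C)(C)C)=C(C)O[Si](C)(C)C)CCCC(C)(C)O[Si](C)(C)C | intermediate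
13 | 1-tert-butoxy-2-[(E)-3,7-dimethyl-7-(trimethylsilyloxy)oct-2-enyl]-1,3-bis(trimethylsilyloxy)buta-1,3-diene | C/C(=C\CC(C(=C)O[Si](C)(C)C)=C(OC(C)(C)C)O[Si](C)(C)C)CCCC(C)(C)O[Si](C)(C)C | intermediate
14 | (2S)-2-Ar-4-(TBSO)-2,3-dihydropyrylium triflate | CC(C)(C)[Si](C)(C)OC1=CC=[O+][C@H](c2ccc(O[Si](C)(C)C(C)(C)C)c(O[Si](C)(C)C(C)(C)C)c2)C1.[O-]S(=O)(=O)C(F)(F)F | intermediate
15 | tert-butyl 4-[(6S)-6-Ar-4-(TBSO)-5,6-dihydro-2H-pyran-2-yl]-2-R-3-(trimethylsilyloxy)but-2-enoate | C/C(=C\CC(C(=O)OC(C)(C)C)=C(CC1C=C(O[Si](C)(C)C(C)(C)C)C[C@@H](c2ccc(O[Si](C)(C)C(C)(C)C)c(O[Si](C)(C)C(C)(C)C)c2)O1)O[Si](C)(C)C)CCCC(C)(C)O[Si](C)(C)C | intermediate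
16 | tert-butyl 4-[(6S)-6-Ar-4-(TBSO)-5,6-dihydro-2H-pyran-2-yl]-2-R-3-oxobutanoate | C/C(=C\CC(C(=O)OC(C)(C)C)C(=O)CC1C=C(O[Si](C)(C)C(C)(C)C)C[C@@H](c2ccc(O[Si](C)(C)C(C)(C)C)c(O[Si](C)(C)C(C)(C)C)c2)O1)CCCC(C)(C)O[Si](C)(C)C | intermediate
17 | tert-butyl 4-[(2S)-2-Ar-4-oxo-3,4-dihydro-2H-pyran-6-yl]-2-R-3-oxobutanoate | C/C(=C\CC(C(=O)OC(C)(C)C)C(=O)CC1=CC(=O)C[C@@H](c2ccc(O[Si](C)(C)C(C)(C)C)c(O[Si](C)(C)C(C)(C)C)c2)O1)CCCC(C)(C)O[Si](C)(C)C | intermediate
18 | acylketene: 17 minus tBuOH, O=C5=C6(R)–C7(=O)–C8H2–(pyranon-6-yl) | C/C(=C\CC(=C=O)C(=O)CC1=CC(=O)C[C@@H](c2ccc(O[Si](C)(C)C(C)(C)C)c(O[Si](C)(C)C(C)(C)C)c2)O1)CCCC(C)(C)O[Si](C)(C)C | intermediate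
19 | hydroxydienylketene: C7 enol tautomer of 18 | C/C(=C\CC(=C=O)C(O)=CC1=CC(=O)C[C@@H](c2ccc(O[Si](C)(C)C(C)(C)C)c(O[Si](C)(C)C(C)(C)C)c2)O1)CCCC(C)(C)O[Si](C)(C)C | intermediate
20 | (2S)-2-Ar-7-hydroxy-6-R-2,3-dihydro-4aH-chromene-4,5-dione, the keto tautomer of 21 | C/C(=C\CC1=C(O)C=C2O[C@H](c3ccc(O[Si](C)(C)C(C)(C)C)c(O[Si](C)(C)C(C)(C)C)c3)CC(=O)C2C1=O)CCCC(C)(C)O[Si](C)(C)C | intermediate
21 | (2S)-2-[3,4-bis(TBSO)phenyl]-5,7-dihydroxy-6-[(E)-3,7-dimethyl-7-(trimethylsilyloxy)oct-2-enyl]chroman-4-one | C/C(=C\Cc1c(O)cc2c(c1O)C(=O)C[C@@H](c1ccc(O[Si](C)(C)C(C)(C)C)c(O[Si](C)(C)C(C)(C)C)c1)O2)CCCC(C)(C)O[Si](C)(C)C | intermediate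
22 | prokinawan, (2S)-2-(3,4-dihydroxyphenyl)-5,7-dihydroxy-6-[(E)-7-hydroxy-3,7-dimethyloct-2-enyl]chroman-4-one | C/C(=C\Cc1c(O)cc2c(c1O)C(=O)C[C@@H](c1ccc(O)c(O)c1)O2)CCCC(C)(C)O | target

**Step count**
- Total step count: 11
- Longest linear sequence: 9 steps (steps 3 to 11, from geraniol)

**Steps most likely to fail**

Step 10 (bears the label).
- What may go wrong: loss of isobutene followed by decarboxylation may outrun ketene formation. The ketene may also dimerise if C4a of the vinylogous ester is too weak a nucleophile for closure.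
- Fallback (known chemistry, sets out from 17, comes back at 21): the C4a–C5 bond is closed as an ionic, metal-templated Claisen (Dieckmann-type) condensation instead of a pericyclic ketene cascade.
- With Mg(OMe)2 in MeOH/THF at rt the C8 methylene is deprotonated and Mg(II) chelates the C7/C5 dicarbonyl unit. The extended enolate then acylates at C4a with expulsion of tert-butoxide.
- This is the biomimetic cyclisation mode known for 3,5,7-triketo esters giving acylphloroglucinols, and neither ketene nor heat is involved.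
- The price is exposure of C2 to a basic medium, so the enantiomeric purity of 21 would have to be verified. No new compound is made (F0).

Step 8.
- What may go wrong: in cation 14 the benzylic C2–O1 bond, activated by the electron-rich aryl group, may ionise and re-close, which erodes the configuration at C2. The silyl triflate may also strip the tert-butyl group from the ketene acetal before C–C bond formation.
- Fallback (sets out from 5, comes back at 17, replaces steps 8 and 9): activation is moved from a cation to a removable acceptor group on C4a that also carries the oxidation level.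
- Electrophilic sulfenylation of 5 (p-TolSCl, CH2Cl2, −78 °C, then Et3N) should give (2S)-2-Ar-5-(p-tolylthio)-2,3-dihydro-4H-pyran-4-one F1.
- Oxidation with mCPBA (1.0 equiv, −78 °C) should give the sulfoxide (2S)-2-Ar-5-(p-tolylsulfinyl)-2,3-dihydro-4H-pyran-4-one F2.
- This doubly activated acceptor should take up 13 at C8a under ZnBr2 catalysis without a silyl triflate. Mild aqueous work-up would then give the α-sulfinyl ketone tert-butyl 4-[(6S)-6-Ar-4-oxo-3-(p-tolylsulfinyl)tetrahydropyran-2-yl]-2-R-3-oxobutanoate F3.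
- Warming F3 in toluene (80 °C, CaCO3) triggers syn-elimination of the sulfenic acid to 17. The sequence of conjugate addition and thermal sulfoxide elimination is known for 3-sulfinylchromones.

Step 9.
- What may go wrong: Pd(II) may be diverted by the β-keto ester enol or the trisubstituted alkene, leading to oxidative cyclisation or dehydrogenation into the side chain. The silyl enol ether may also simply be protodesilylated to the saturated ketone.
- Fallback (sets out from 16, comes back at 17): the metal-mediated dehydrosilylation is replaced by a chalcogen syn-elimination.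
- PhSeCl (1.0 equiv, CH2Cl2, −78 °C) should convert the silyl enol ether irreversibly into the α-selenide tert-butyl 4-[(6S)-6-Ar-4-oxo-3-(phenylselanyl)tetrahydropyran-2-yl]-2-R-3-oxobutanoate F4.
- H2O2/pyridine at 0 °C should oxidise it to the selenoxide tert-butyl 4-[(6S)-6-Ar-4-oxo-3-(phenylseleninyl)tetrahydropyran-2-yl]-2-R-3-oxobutanoate F5.
- F5 eliminates towards the only available β-hydrogen (C8a–H) below room temperature and gives 17.

**Further compounds**
F0 | step 10 | none | none
F1 | step 8 | (2S)-2-Ar-5-(p-tolylthio)-2,3-dihydro-4H-pyran-4-one | O=C1C[C@@H](c2ccc(O[Si](C)(C)C(C)(C)C)c(O[Si](C)(C)C(C)(C)C)c2)OC=C1Sc3ccc(C)cc3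
F2 | step 8 | (2S)-2-Ar-5-(p-tolylsulfinyl)-2,3-dihydro-4H-pyran-4-one | O=C1C[C@@H](c2ccc(O[Si](C)(C)C(C)(C)C)c(O[Si](C)(C)C(C)(C)C)c2)OC=C1S(=O)c3ccc(C)cc3
F3 | step 8 | tert-butyl 4-[(6S)-6-Ar-4-oxo-3-(p-tolylsulfinyl)tetrahydropyran-2-yl]-2-R-3-oxobutanoate | C/C(=C\CC(C(=O)OC(C)(C)C)C(=O)CC1O[C@H](c2ccc(O[Si](C)(C)C(C)(C)C)c(O[Si](C)(C)C(C)(C)C)c2)CC(=O)C1S(=O)c3ccc(C)cc3)CCCC(C)(C)O[Si](C)(C)C
F4 | step 9 | tert-butyl 4-[(6S)-6-Ar-4-oxo-3-(phenylselanyl)tetrahydropyran-2-yl]-2-R-3-oxobutanoate | C/C(=C\CC(C(=O)OC(C)(C)C)C(=O)CC1O[C@H](c2ccc(O[Si](C)(C)C(C)(C)C)c(O[Si](C)(C)C(C)(C)C)c2)CC(=O)C1[Se]c3ccccc3)CCCC(C)(C)O[Si](C)(C)C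
F5 | step 9 | tert-butyl 4-[(6S)-6-Ar-4-oxo-3-(phenylseleninyl)tetrahydropyran-2-yl]-2-R-3-oxobutanoate | C/C(=C\CC(C(=O)OC(C)(C)C)C(=O)CC1O[C@H](c2ccc(O[Si](C)(C)C(C)(C)C)c(O[Si](C)(C)C(C)(C)C)c2)CC(=O)C1[Se](=O)c3ccccc3)CCCC(C)(C)O[Si](C)(C)C
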